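**Strategy.** Ring B (numbered C1 = carbon bearing the ring A oxygen, C3 = chain carbon, C5 = methoxy carbon, C6 = hydroxyl carbon) is disconnected into a four-carbon cyclobutenone and a two-carbon alkyne that already carries the crowded diaryl ether oxygen. One thermal operation merges the 3-substituted cyclobutenone (C2, C3 with its chain, C4, C5) with the ethynyl ether of ring A (C1, C6) into a 3-aryloxy-5-alkylphenol. This exploits the mutual meta relationship in ring B of the C1 aryloxy oxygen, the C3 chain and the C5 oxygen. The precursors are a silyl-protected 3-(3-hydroxypropyl)cyclobutenone and 2,6-dimethoxy-4-propylphenyl ethynyl ether. O-Methylation at C5, lithiation and hydroxylation at C6, and desilylation finish the target.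

Key step: step 6

Remark: the target has no stereocentre. The alkene geometry of 8, the racemic centre of transient 13 and the alkene geometry of transient 14 do not reach the product. Ynol ether 11 is assumed to be made last and used at once as a cold solution.

**Step 1**
Reactants: 1 pent-4-yn-1-ol
Product: 2 tert-butyldimethyl(pent-4-yn-1-yloxy)silane
Conditions: TBSCl, imidazole, CH2Cl2, 0 °C → rt
Reagents that add atoms: tert-butyldimethylsilyl chloride, CC(C)(C)[Si](C)(C)Cl
Why: Imidazole-promoted O-silylation of an unhindered primary alcohol (silyl ether protection) is reliable and leaves the terminal alkyne untouched.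

**Step 2**
Reactants: 2 tert-butyldimethyl(pent-4-yn-1-yloxy)silane; 3 trichloroacetyl chloride
Product: 4 4,4-dichloro-3-[3-(tert-butyldimethylsilyloxy)propyl]cyclobut-2-en-1-one
Conditions: Zn–Cu couple, Et2O/DME, rt, slow addition of 3
Reagents that add atoms: none
Why: Dichloroketene made by zinc dehalogenation of 3 should add to the alkyne in a ketene–alkyne (2+2) cycloaddition in which the terminal alkyne carbon bonds to the ketene carbonyl carbon, placing the chain at C3, while DME ties up ZnCl2 and spares the silyl ether.

**Step 3**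
Reactants: 4 4,4-dichloro-3-[3-(tert-butyldimethylsilyloxy)propyl]cyclobut-2-en-1-one
Product: 5 3-[3-(tert-butyldimethylsilyloxy)propyl]cyclobut-2-en-1-one
Conditions: Zn dust, TMEDA, AcOH, EtOH, 0 °C → rt
Reagents that add atoms: none
Why: Zinc-mediated reductive dechlorination of the α,α-dichloroketone, buffered by TMEDA/AcOH, should remove both chlorines without isomerising the strained enone or cleaving the silyl ether.

**Step 4**
Reactants: 6 2,6-dimethoxy-4-propylphenol; 7 trichloroethylene
Product: 8 2-{[(E)-1,2-dichloroethenyl]oxy}-1,3-dimethoxy-5-propylbenzene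
Conditions: K2CO3, DMF, 70 °C, N2
Reagents that add atoms: none
Why: Base-induced loss of HCl from 7 gives dichloroacetylene only transiently in solution, and anti addition of the phenoxide of 6 to this linear, unhindered electrophile (nucleophilic addition to a haloalkyne) should give the (E)-dichlorovinyl ether, whose geometry is irrelevant to the next step.

**Step 5**
Reactants: 8 2-{[(E)-1,2-dichloroethenyl]oxy}-1,3-dimethoxy-5-propylbenzene
Product: 11 2-(ethynyloxy)-1,3-dimethoxy-5-propylbenzene, via chloroethynyl ether 9 (not isolated), via lithium aryloxyacetylide 10 (not isolated)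
Conditions: n-BuLi (2.3 equiv), Et2O, −78 → −40 °C; H2O, −78 °C; cold pentane extraction, basic alumina plug, kept as a cold solution
Reagents that add atoms: none
Why: Dehydrochlorination of 8 gives chloroalkyne 9, chlorine–lithium exchange with the second equivalent gives acetylide 10, and a neutral cold quench should deliver the terminal ynol ether (elimination/halogen–metal exchange route to alkynyl ethers) without acid-induced hydration.

**Step 6**
Reactants: 5 3-[3-(tert-butyldimethylsilyloxy)propyl]cyclobut-2-en-1-one; 11 2-(ethynyloxy)-1,3-dimethoxy-5-propylbenzene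
Product: 16 3-(2,6-dimethoxy-4-propylphenoxy)-5-[3-(tert-butyldimethylsilyloxy)propyl]phenol, via vinylketene 12 (not isolated), via 4-vinylcyclobutenone 13 (not isolated), via dienylketene 14 (not isolated), via cyclohexadienone 15 (not isolated)
Conditions: 11 (1.5 equiv), degassed PhMe, 80 °C then 110 °C, sealed tube; then K2CO3, MeOH, rt
Reagents that add atoms: none
Why: At 80 °C cyclobutenone 5 should open reversibly (four-electron electrocyclic ring opening) to vinylketene 12, whose ketene C=C is captured by the electron-rich alkyne of 11 in a (2+2) cycloaddition to give 4-vinylcyclobutenone 13. Further heating opens 13 to dienylketene 14, and ring B closes by a thermal disrotatory six-electron electrocyclisation between the ketene carbon (C5) and the terminal methylene (C4) to give dienone 15, which tautomerises to phenol 16. The closest known reaction is the Danheiser benzannulation of 3-alkylcyclobutenones with alkoxyacetylenes, which gives 5-alkylresorcinol monoethers, and an aryl ethynyl ether belongs to the same ynol ether class. No stereocentre persists, since the single centre of 13 is racemic and is erased on ring opening. The step needs regiocontrol in the ketene–alkyne union, which the polarisation of the ynol ether supplies: its nucleophilic terminal CH (C6) bonds to the ketene carbonyl carbon (C5) and its oxygen-bearing carbon (C1) bonds to C2, so the aryloxy group ends meta to the new hydroxyl. The alkyne must also outlast the ketene, which is favoured because an aryl ether has no β-hydrogen for retro-ene loss and the two flanking methoxy groups shield it, while the closing K2CO3/MeOH treatment returns any phenol acylated by 12.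

**Step 7**
Reactants: 16 3-(2,6-dimethoxy-4-propylphenoxy)-5-[3-(tert-butyldimethylsilyloxy)propyl]phenol
Product: 17 tert-butyl{3-[3-(2,6-dimethoxy-4-propylphenoxy)-5-methoxyphenyl]propoxy}dimethylsilane
Conditions: MeI, K2CO3, acetone, reflux
Reagents that add atoms: iodomethane, CI
Why: Williamson O-methylation of an unhindered phenol is dependable, and the alkyl silyl ether and diaryl ether are inert to carbonate.

**Step 8**
Reactants: 17 tert-butyl{3-[3-(2,6-dimethoxy-4-propylphenoxy)-5-methoxyphenyl]propoxy}dimethylsilane
Product: 20 2-(2,6-dimethoxy-4-propylphenoxy)-6-methoxy-4-[3-(tert-butyldimethylsilyloxy)propyl]phenol, via aryllithium 18 (not isolated), via lithium aryltrimethoxyborate 19 (not isolated)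
Conditions: n-BuLi, THF, 0 °C; B(OMe)3, −78 °C → rt; AcOH then 30% aq H2O2, 0 °C → rt
Reagents that add atoms: hydrogen peroxide, OO
Why: Directed ortho-metalation should occur at C6 of ring B, the only C–H flanked by two ether oxygens (ring A and the other ring B positions have one ortho oxygen each), and borate trapping followed by peroxide-induced 1,2-aryl migration from boron to oxygen converts the C–Li bond into C–OH.

**Step 9**
Reactants: 20 2-(2,6-dimethoxy-4-propylphenoxy)-6-methoxy-4-[3-(tert-butyldimethylsilyloxy)propyl]phenol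
Product: 21 2-(2,6-dimethoxy-4-propylphenoxy)-4-(3-hydroxypropyl)-6-methoxyphenol (target)
Conditions: CSA (cat.), MeOH, 0 °C → rt
Reagents that add atoms: none
Why: Acid-catalysed methanolysis of the primary silyl ether should free the alcohol while the ethers and the phenol are inert, and it avoids the air-sensitive electron-rich phenoxide that fluoride or base would generate.

**Compound list**
1 | pent-4-yn-1-ol | C#CCCCO | starting material
2 | tert-butyldimethyl(pent-4-yn-1-yloxy)silane | C#CCCCO[Si](C)(C)C(C)(C)C | intermediate
3 | trichloroacetyl chloride | ClC(Cl)(Cl)C(Cl)=O | starting material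
4 | 4,4-dichloro-3-[3-(tert-butyldimethylsilyloxy)propyl]cyclobut-2-en-1-one | O=C1C=C(CCCO[Si](C)(C)C(C)(C)C)C1(Cl)Cl | intermediate
5 | 3-[3-(tert-butyldimethylsilyloxy)propyl]cyclobut-2-en-1-one | O=C1CC(CCCO[Si](C)(C)C(C)(C)C)=C1 | intermediate
6 | 2,6-dimethoxy-4-propylphenol | CCCc1cc(OC)c(O)c(OC)c1 | starting material
7 | trichloroethylene | ClC=C(Cl)Cl | starting material
8 | 2-{[(E)-1,2-dichloroethenyl]oxy}-1,3-dimethoxy-5-propylbenzene | CCCc1cc(OC)c(O/C(Cl)=C\Cl)c(OC)c1 | intermediate
9 | 2-[(chloroethynyl)oxy]-1,3-dimethoxy-5-propylbenzene | CCCc1cc(OC)c(OC#CCl)c(OC)c1 | intermediate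
10 | lithium (2,6-dimethoxy-4-propylphenoxy)ethynide | CCCc1cc(OC)c(OC#C[Li])c(OC)c1 | intermediate
11 | 2-(ethynyloxy)-1,3-dimethoxy-5-propylbenzene | CCCc1cc(OC)c(OC#C)c(OC)c1 | intermediate
12 | 3-[3-(tert-butyldimethylsilyloxy)propyl]buta-1,3-dien-1-one | O=C=CC(=C)CCCO[Si](C)(C)C(C)(C)C | intermediate
13 | 3-(2,6-dimethoxy-4-propylphenoxy)-4-[5-(tert-butyldimethylsilyloxy)pent-1-en-2-yl]cyclobut-2-en-1-one (racemic) | O=C1C=C(Oc2c(OC)cc(CCC)cc2OC)C1C(=C)CCCO[Si](C)(C)C(C)(C)C | intermediate
14 | (3E)-3-(2,6-dimethoxy-4-propylphenoxy)-5-[3-(tert-butyldimethylsilyloxy)propyl]hexa-1,3,5-trien-1-one | O=C=C/C(Oc1c(OC)cc(CCC)cc1OC)=C\C(=C)CCCO[Si](C)(C)C(C)(C)C | intermediate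
15 | 3-(2,6-dimethoxy-4-propylphenoxy)-5-[3-(tert-butyldimethylsilyloxy)propyl]cyclohexa-2,4-dien-1-one | O=C1C=C(Oc2c(OC)cc(CCC)cc2OC)C=C(CCCO[Si](C)(C)C(C)(C)C)C1 | intermediate
16 | 3-(2,6-dimethoxy-4-propylphenoxy)-5-[3-(tert-butyldimethylsilyloxy)propyl]phenol | CCCc1cc(OC)c(Oc2cc(O)cc(CCCO[Si](C)(C)C(C)(C)C)c2)c(OC)c1 | intermediate
17 | tert-butyl{3-[3-(2,6-dimethoxy-4-propylphenoxy)-5-methoxyphenyl]propoxy}dimethylsilane | CCCc1cc(OC)c(Oc2cc(OC)cc(CCCO[Si](C)(C)C(C)(C)C)c2)c(OC)c1 | intermediate
18 | {2-(2,6-dimethoxy-4-propylphenoxy)-6-methoxy-4-[3-(tert-butyldimethylsilyloxy)propyl]phenyl}lithium | CCCc1cc(OC)c(Oc2cc(CCCO[Si](C)(C)C(C)(C)C)cc(OC)c2[Li])c(OC)c1 | intermediate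
19 | lithium {2-(2,6-dimethoxy-4-propylphenoxy)-6-methoxy-4-[3-(tert-butyldimethylsilyloxy)propyl]phenyl}trimethoxyborate | [Li+].CCCc1cc(OC)c(Oc2cc(CCCO[Si](C)(C)C(C)(C)C)cc(OC)c2[B-](OC)(OC)OC)c(OC)c1 | intermediate
20 | 2-(2,6-dimethoxy-4-propylphenoxy)-6-methoxy-4-[3-(tert-butyldimethylsilyloxy)propyl]phenol | CCCc1cc(OC)c(Oc2cc(CCCO[Si](C)(C)C(C)(C)C)cc(OC)c2O)c(OC)c1 | intermediate
21 | 2-(2,6-dimethoxy-4-propylphenoxy)-4-(3-hydroxypropyl)-6-methoxyphenol | CCCc1cc(OC)c(Oc2cc(CCCO)cc(OC)c2O)c(OC)c1 | target

**Step count and risk**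

Total: 9 steps. Longest linear sequence: 7 steps (steps 1, 2, 3, 6, 7, 8, 9); the ynol ether branch (steps 4, 5) joins at step 6.

Steps most likely to fail:

- **Step 6.** Thermal oligomerisation of the terminal ynol ether could outrun its capture by the vinylketene, or the donor-substituted vinylcyclobutenone could revert instead of opening towards the dienylketene, so that ring B does not form. The fallback builds the diaryl ether on a preformed arene; it sets out from phenol 6 and returns to the route at 17. Commercial 1,3-dibromo-5-methoxybenzene F1 would undergo single bromine–lithium exchange (n-BuLi, Et2O, −78 °C), and the aryllithium would open oxetane in the presence of BF3·OEt2 to give 3-(3-bromo-5-methoxyphenyl)propan-1-ol F2. Silylation (TBSCl, imidazole) would give [3-(3-bromo-5-methoxyphenyl)propoxy](tert-butyl)dimethylsilane F3. Ullmann-type coupling of F3 with 6 (CuI, picolinic acid, K3PO4, DMSO, 90 °C) would then give 17, after which steps 8 and 9 apply unchanged.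

- **Step 8.** The di-ortho-oxygenated aryl borate could lose boron by protodeboronation before oxygen insertion, or borylation at the crowded carbon could be incomplete. The fallback replaces the C–B intermediate by a C–C intermediate that is cleaved oxidatively; it sets out from 17 and returns at 20. Aryllithium 18, generated as before, would be quenched with DMF to give 2-(2,6-dimethoxy-4-propylphenoxy)-6-methoxy-4-[3-(tert-butyldimethylsilyloxy)propyl]benzaldehyde F4. Baeyer–Villiger oxidation of this electron-rich aldehyde (mCPBA, NaHCO3, CH2Cl2, 0 °C) would give 2-(2,6-dimethoxy-4-propylphenoxy)-6-methoxy-4-[3-(tert-butyldimethylsilyloxy)propyl]phenyl formate F5, and methanolysis (K2CO3, MeOH) would give 20.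

- **Step 2.** ZnCl2 released during ketene generation could strip the silyl ether, or dichloroketene could oligomerise faster than it adds to the alkyne. The fallback is a zinc-free keteniminium–alkyne (2+2) cycloaddition; it sets out from alkyne 2 and returns at cyclobutenone 5, bypassing 4 and step 3. N,N-Dimethylacetamide, Tf2O and 2,4,6-collidine in 1,2-dichloroethane at reflux would generate the keteniminium triflate, which adds to 2 with the same regiochemistry to give N-{3-[3-(tert-butyldimethylsilyloxy)propyl]cyclobut-2-en-1-ylidene}-N-methylmethanaminium trifluoromethanesulfonate F6. Hydrolysis with aqueous NaHCO3 would give 5.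

**Further compounds**
F1 | step 6 | 1,3-dibromo-5-methoxybenzene | COc1cc(Br)cc(Br)c1
F2 | step 6 | 3-(3-bromo-5-methoxyphenyl)propan-1-ol | COc1cc(Br)cc(CCCO)c1
F3 | step 6 | [3-(3-bromo-5-methoxyphenyl)propoxy](tert-butyl)dimethylsilane | COc1cc(Br)cc(CCCO[Si](C)(C)C(C)(C)C)c1
F4 | step 8 | 2-(2,6-dimethoxy-4-propylphenoxy)-6-methoxy-4-[3-(tert-butyldimethylsilyloxy)propyl]benzaldehyde | CCCc1cc(OC)c(Oc2cc(CCCO[Si](C)(C)C(C)(C)C)cc(OC)c2C=O)c(OC)c1
F5 | step 8 | 2-(2,6-dimethoxy-4-propylphenoxy)-6-methoxy-4-[3-(tert-butyldimethylsilyloxy)propyl]phenyl formate | CCCc1cc(OC)c(Oc2cc(CCCO[Si](C)(C)C(C)(C)C)cc(OC)c2OC=O)c(OC)c1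
F6 | step 2 | N-{3-[3-(tert-butyldimethylsilyloxy)propyl]cyclobut-2-en-1-ylidene}-N-methylmethanaminium trifluoromethanesulfonate | C[N+](C)=C1C=C(CCCO[Si](C)(C)C(C)(C)C)C1.[O-]S(=O)(=O)C(F)(F)F
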